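The four phenols are masked as benzyl ethers, the C4 carbinol is traced back to a ketone and a methoxycarbonyl group is added at C5 as activator; the oxane ring is then cut at C2–C3, C5–C6 and O1–C6.
The enabling feature lies in the oxane ring (O1; C2 with the 3,4-dihydroxy-5-methoxyphenyl group; C4 with OH; C6 with the arylethyl chain): C3, C4 and C5 with the C4 oxygen are the methyl, keto and methylene carbons of an acetoacetate, and C2 and C6, the two carbons on O1, are each the carbonyl carbon of an aldehyde.
In the forward direction the bis-silyl dienolate of methyl acetoacetate and the two benzyl-protected aldehydes are made in parallel and joined in one flask, in the order aldol (C2–C3), Knoevenagel condensation (C5–C6), oxa-Michael closure (O1–C6); this is the only ring-forming event.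
C2 comes from the (S)-BINOL–titanium catalyst of the aldol stage; C6 from the reversible ring closure, which settles on the 2,6-cis chair with both groups equatorial; C4 from equatorial hydride attack on that chair, giving the axial alcohol trans to both substituents.
Removal of the ester group, ketone reduction and hydrogenolysis of the four benzyl ethers then give the (2S,4S,6S) target.

Key step: step 6

Assumption: the (S)-BINOL–titanium catalyst is taken to deliver the (S)-carbinol from the aryl aldehyde, the sense expected for benzaldehydes with this catalyst family; should the opposite sense be found, (R)-BINOL is used and nothing else changes.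

Step 1
Reactants: 1 methyl acetoacetate
Product: 2 methyl (E)-3-(trimethylsilyloxy)but-2-enoate
Conditions: TMSCl, Et3N, hexane, rt; filtration, distillation
Reagents that add atoms: chlorotrimethylsilane, C[Si](C)(C)Cl
Why: Silyl enol ether formation: the enol oxygen of the β-keto ester is silylated by TMSCl with triethylamine as base, and the alkene geometry is of no account because this bond becomes the C2–C3 single bond of the diene.

Step 2
Reactants: 2 methyl (E)-3-(trimethylsilyloxy)but-2-enoate
Product: 3 (1Z)-1-methoxy-1,3-bis(trimethylsilyloxy)buta-1,3-diene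
Conditions: LDA, THF, −78 °C; TMSCl, −78 °C → rt; non-aqueous work-up, distillation
Reagents that add atoms: chlorotrimethylsilane, C[Si](C)(C)Cl
Why: Deprotonation of the γ-methyl group by LDA gives the extended (vinylogous) ester dienolate, which TMSCl traps on oxygen to give the 1,3-bis(silyloxy)diene, the standard preparation of this dienolate equivalent.

Step 3
Reactants: 4 3,4-dihydroxy-5-methoxybenzaldehyde (5-hydroxyvanillin)
Product: 5 3,4-bis(benzyloxy)-5-methoxybenzaldehyde
Conditions: BnBr, K2CO3, DMF, 60 °C
Reagents that add atoms: benzyl bromide, BrCc1ccccc1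
Why: Williamson ether synthesis on both phenols with carbonate as base; the aromatic aldehyde has no α-hydrogen and is unaffected.

Step 4
Reactants: 6 3-(3,4-dihydroxyphenyl)propanoic acid
Product: 7 benzyl 3-[3,4-bis(benzyloxy)phenyl]propanoate
Conditions: BnBr (3.3 equiv), K2CO3, DMF, 60 °C, under N2
Reagents that add atoms: benzyl bromide, BrCc1ccccc1
Why: Williamson alkylation of the two phenoxides and of the carboxylate in one operation masks catechol and acid together, the benzyl ester being a convenient handle for the partial reduction that follows.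

Step 5
Reactants: 7 benzyl 3-[3,4-bis(benzyloxy)phenyl]propanoate
Product: 8 3-[3,4-bis(benzyloxy)phenyl]propanal
Conditions: DIBAL-H (1.1 equiv), toluene, −78 °C; aq. Rochelle salt
Reagents that add atoms: none
Why: Partial reduction of an ester with DIBAL-H: at −78 °C the tetrahedral aluminium hemiacetal is stable and releases the aldehyde only on aqueous work-up, while the benzyl ethers are inert.

Step 6
Reactants: 3 (1Z)-1-methoxy-1,3-bis(trimethylsilyloxy)buta-1,3-diene; 5 3,4-bis(benzyloxy)-5-methoxybenzaldehyde; 8 3-[3,4-bis(benzyloxy)phenyl]propanal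
Product: 12 methyl (2S,6S)-6-[3,4-bis(benzyloxy)-5-methoxyphenyl]-2-{2-[3,4-bis(benzyloxy)phenyl]ethyl}-4-hydroxy-5,6-dihydro-2H-pyran-3-carboxylate (enol tautomer of the 2,6-cis keto ester), via bis-silyl aldol adduct 9 (not isolated), via δ-hydroxy-β-keto ester 10 (not isolated), via Knoevenagel alkylidene 11 (not isolated)
Conditions: (S)-BINOL (cat.), Ti(OiPr)4 (cat.), LiCl (cat.), THF, rt, 5 then 3 (1.1 equiv); MeOH, PPTS (cat.), 0 °C; evaporation, CH2Cl2; 8, Yb(OTf)3 (cat.), rt
Reagents that add atoms: none
Why: The (S)-BINOL–titanium Lewis acid binds aldehyde 5 and the unsubstituted CH2 terminus of dienolate 3 adds to one carbonyl face in an open transition state (vinylogous Mukaiyama aldol, C2–C3 in target numbering) to give silylated adduct 9; buffered methanolysis releases hydroxy keto ester 10, whose active methylene condenses with aldehyde 8 under Yb(OTf)3 (Knoevenagel, C5–C6) to alkylidene 11, and the carbinol oxygen then adds to the doubly activated alkene (oxa-Michael, O1–C6). The closest known reaction type is the asymmetric one-pot Maitland–Japp synthesis of oxan-4-ones from this dienolate and two different aldehydes. The one ring closes in the 6-endo-trig mode. The aryl-bearing centre is fixed by the chiral catalyst, and the chain-bearing centre by thermodynamic control, since the oxa-Michael addition is reversible and drains into the chair with both substituents equatorial (2,6-cis). The step needs chemoselectivity between the two aldehydes and an intact benzylic C–O bond: the aryl aldehyde is alone in the flask during the aldol and cannot enolise, the enolisable aldehyde enters only once a β-keto ester is present to capture it, and PPTS in methanol followed by a lanthanide triflate is too weakly acidic to ionise a benzylic carbinol whose para-benzyloxy group is twisted out of conjugation by its two ortho neighbours.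

Step 7
Reactants: 12 methyl (2S,6S)-6-[3,4-bis(benzyloxy)-5-methoxyphenyl]-2-{2-[3,4-bis(benzyloxy)phenyl]ethyl}-4-hydroxy-5,6-dihydro-2H-pyran-3-carboxylate
Product: 13 (2S,6S)-2-[3,4-bis(benzyloxy)-5-methoxyphenyl]-6-{2-[3,4-bis(benzyloxy)phenyl]ethyl}oxan-4-one
Conditions: DMF/H2O, 160 °C (microwave)
Reagents that add atoms: none
Why: Krapcho-type dealkoxycarbonylation: water in hot DMF hydrolyses the β-keto ester and the β-keto acid loses CO2, and because any retro-oxa-Michael opening breaks only one C–O bond at a time the ring recloses to the same, more stable cis isomer with both centres unchanged.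

Step 8
Reactants: 13 (2S,6S)-2-[3,4-bis(benzyloxy)-5-methoxyphenyl]-6-{2-[3,4-bis(benzyloxy)phenyl]ethyl}oxan-4-one
Product: 14 (2S,4S,6S)-2-[3,4-bis(benzyloxy)-5-methoxyphenyl]-6-{2-[3,4-bis(benzyloxy)phenyl]ethyl}oxan-4-ol
Conditions: L-Selectride, THF, −78 °C; H2O
Reagents that add atoms: none
Why: Diastereoselective ketone reduction with a bulky trialkylborohydride: the 2,6-diequatorial chair is locked, L-Selectride approaches along the less hindered equatorial trajectory and the hydroxyl ends up axial, which is the (4S) alcohol trans to both ring substituents.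

Step 9
Reactants: 14 (2S,4S,6S)-2-[3,4-bis(benzyloxy)-5-methoxyphenyl]-6-{2-[3,4-bis(benzyloxy)phenyl]ethyl}oxan-4-ol
Product: 15 (2S,4S,6S)-2-(3,4-dihydroxy-5-methoxyphenyl)-6-[2-(3,4-dihydroxyphenyl)ethyl]oxan-4-ol
Conditions: H2 (1 atm), Pd/C, EtOAc/MeOH, rt
Reagents that add atoms: none
Why: Catalytic hydrogenolysis cleaves aryl benzyl ethers far faster than the benzylic dialkyl ether C2–O1 held in the ring, and the aryl methyl ether and the secondary alcohol are inert, so stopping at the uptake of four equivalents of hydrogen should leave the oxane and its three stereocentres intact.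

Compound list
1 | methyl acetoacetate | COC(=O)CC(C)=O | starting material
2 | methyl (E)-3-(trimethylsilyloxy)but-2-enoate (E drawn; geometry immaterial) | COC(=O)/C=C(\C)O[Si](C)(C)C | intermediate
3 | (1Z)-1-methoxy-1,3-bis(trimethylsilyloxy)buta-1,3-diene | CO/C(O[Si](C)(C)C)=C/C(=C)O[Si](C)(C)C | intermediate
4 | 3,4-dihydroxy-5-methoxybenzaldehyde (5-hydroxyvanillin) | COc1cc(C=O)cc(O)c1O | starting material
5 | 3,4-bis(benzyloxy)-5-methoxybenzaldehyde | COc1cc(C=O)cc(OCc2ccccc2)c1OCc1ccccc1 | intermediate
6 | 3-(3,4-dihydroxyphenyl)propanoic acid | OC(=O)CCc1ccc(O)c(O)c1 | starting material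
7 | benzyl 3-[3,4-bis(benzyloxy)phenyl]propanoate | O=C(CCc1ccc(OCc2ccccc2)c(OCc2ccccc2)c1)OCc1ccccc1 | intermediate
8 | 3-[3,4-bis(benzyloxy)phenyl]propanal | O=CCCc1ccc(OCc2ccccc2)c(OCc2ccccc2)c1 | intermediate
9 | methyl (2Z,5S)-5-[3,4-bis(benzyloxy)-5-methoxyphenyl]-3,5-bis(trimethylsilyloxy)pent-2-enoate (2Z drawn; enol ether geometry immaterial) | COC(=O)/C=C(O[Si](C)(C)C)/C[C@H](O[Si](C)(C)C)c1cc(OC)c(OCc2ccccc2)c(OCc2ccccc2)c1 | intermediate (not isolated)
10 | methyl (5S)-5-[3,4-bis(benzyloxy)-5-methoxyphenyl]-5-hydroxy-3-oxopentanoate | COC(=O)CC(=O)C[C@H](O)c1cc(OC)c(OCc2ccccc2)c(OCc2ccccc2)c1 | intermediate (not isolated)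
11 | methyl (2Z,5S)-2-{3-[3,4-bis(benzyloxy)phenyl]propylidene}-5-[3,4-bis(benzyloxy)-5-methoxyphenyl]-5-hydroxy-3-oxopentanoate (2Z drawn; both alkene isomers cyclise) | COC(=O)/C(=C\CCc1ccc(OCc2ccccc2)c(OCc2ccccc2)c1)C(=O)C[C@H](O)c1cc(OC)c(OCc2ccccc2)c(OCc2ccccc2)c1 | intermediate (not isolated)
12 | methyl (2S,6S)-6-[3,4-bis(benzyloxy)-5-methoxyphenyl]-2-{2-[3,4-bis(benzyloxy)phenyl]ethyl}-4-hydroxy-5,6-dihydro-2H-pyran-3-carboxylate | COc1cc([C@@H]2CC(O)=C(C(=O)OC)[C@H](CCc3ccc(OCc4ccccc4)c(OCc4ccccc4)c3)O2)cc(OCc2ccccc2)c1OCc1ccccc1 | intermediate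
13 | (2S,6S)-2-[3,4-bis(benzyloxy)-5-methoxyphenyl]-6-{2-[3,4-bis(benzyloxy)phenyl]ethyl}oxan-4-one | COc1cc([C@@H]2CC(=O)C[C@H](CCc3ccc(OCc4ccccc4)c(OCc4ccccc4)c3)O2)cc(OCc2ccccc2)c1OCc1ccccc1 | intermediate
14 | (2S,4S,6S)-2-[3,4-bis(benzyloxy)-5-methoxyphenyl]-6-{2-[3,4-bis(benzyloxy)phenyl]ethyl}oxan-4-ol | COc1cc([C@@H]2C[C@@H](O)C[C@H](CCc3ccc(OCc4ccccc4)c(OCc4ccccc4)c3)O2)cc(OCc2ccccc2)c1OCc1ccccc1 | intermediate
15 | (2S,4S,6S)-2-(3,4-dihydroxy-5-methoxyphenyl)-6-[2-(3,4-dihydroxyphenyl)ethyl]oxan-4-ol | COc1cc([C@@H]2C[C@@H](O)C[C@H](CCc3ccc(O)c(O)c3)O2)cc(O)c1O | target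

Total step count: 9. Longest linear sequence: 6 steps (6 → 7 → 8 → 12 → 13 → 14 → 15; the branch from 1 is equally long).

Steps most likely to fail

Step 6. The enantiomeric purity of the aryl carbinol may suffer from incomplete facial discrimination in the aldol stage or from partial ionisation of the benzylic C–O bond in the second stage. Self-condensation of the enolisable aldehyde may also outrun the Knoevenagel condensation while titanium residues are present. The fallback sets out from aldehyde 5 and replaces catalyst control by auxiliary control with isolation. A tin(II) triflate/N-ethylpiperidine acetate aldol (Nagao type) of 5 with (R)-3-acetyl-4-isopropyl-1,3-thiazolidine-2-thione should give (3S)-3-[3,4-bis(benzyloxy)-5-methoxyphenyl]-3-hydroxy-1-[(4R)-4-isopropyl-2-thioxo-1,3-thiazolidin-3-yl]propan-1-one F1. The (R)-auxiliary is chosen because the chelated chair model predicts the (S)-carbinol from it, and the minor diastereomer is removed by chromatography. Displacement of the auxiliary with potassium methyl malonate, MgCl2 and imidazole in THF (decarboxylative Claisen condensation) then gives hydroxy keto ester 10 as an isolated compound. In a separate flask, free of titanium, 10 is condensed with aldehyde 8 under Yb(OTf)3 in CH2Cl2, and the route is rejoined at 12.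

Step 9. Hydrogenolysis may run on into the cyclic benzylic C2–O1 bond and open the ring before the last benzyl ether has gone. The fallback goes from 14 directly to 15 without hydrogen: BCl3 with pentamethylbenzene as cation scavenger in CH2Cl2 at −78 °C, a Lewis-acid dealkylation. At this temperature the aryl methyl ether should be retained and the benzyl cations are captured by the scavenger. This fallback passes through no new compound (F0).

Step 5. The reduction may overshoot the aldehyde oxidation level if the tetrahedral aluminium intermediate collapses before the quench. The fallback sets out from ester 7 and takes the reduction deliberately to the alcohol: LiAlH4 in THF at 0 °C should give 3-[3,4-bis(benzyloxy)phenyl]propan-1-ol F2. Oxidation of F2 with Dess–Martin periodinane in CH2Cl2 then returns to the route at aldehyde 8.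

Further compounds
F1 | step 6 | (3S)-3-[3,4-bis(benzyloxy)-5-methoxyphenyl]-3-hydroxy-1-[(4R)-4-isopropyl-2-thioxo-1,3-thiazolidin-3-yl]propan-1-one | COc1cc([C@@H](O)CC(=O)N2[C@H](C(C)C)CSC2=S)cc(OCc2ccccc2)c1OCc1ccccc1
F0 | step 9 | none | none
F2 | step 5 | 3-[3,4-bis(benzyloxy)phenyl]propan-1-ol | OCCCc1ccc(OCc2ccccc2)c(OCc2ccccc2)c1
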